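A direct plan would follow the presumed biogenesis: the fully substituted 3-geranyl-5-prenyl-isobutyrylphloroglucinol A1 would be dearomatised by C-alkylation with a chiral lavandulyl-type electrophile, and ring B would be closed by capture of a tertiary cation at the acyl-bearing carbon to give the type A bicyclo[3.3.1]nonane A2.
An oxidative radical cascade would then forge C3–C11 and C12–C13 to give the cage A3, whose extra isopropenyl group on C13 would finally be cut out.
Its weakest steps would be:
- the alkylative dearomatisation of A1, in which neither the site of alkylation nor the new quaternary centre C5 would be controlled, so that isomeric bicycles would have to be separated;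
- the radical cascade from A2, in which the 7-exo closure would compete with other modes and C11 would be left to substrate control;
- the two-step removal of the isopropenyl carbons from A3, which would add length without adding complexity.

The route rests on cutting the cage at C7–C10, C1–C2 and C5–C9, so that it grows around a cyclopentane whose quaternary carbon C3 is set once by catalysis. The key step exploits the lone CH2 carbon C10 between the methine C7 of ring B and the cyclopentane: a decarboxylative 7-endo radical cyclisation onto the exocyclic alkene C11=C10 closes the seven-membered ring through C3, C4, C5, C6, C7, C10 and C11 and relays C3 to C7 and C11. C5 and C1 then follow as bridgeheads, and ring A is closed last by a Claisen condensation. Nothing is dearomatised, and no oxidative cascade or carbon excision is needed.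

Key step: step 9

Remark (numbering used throughout): C1 is the acyl-bearing bridgehead, C2, C4 and C9 the ring ketones (C9 between C1 and C5), C3 the quaternary carbon shared with the cyclopentane, C5 the geranyl-bearing bridgehead, C6 CH2, C7 CH, C8 CMe2, C10 CH2, C11 CH, C12 CMe2, and C13–C14 the CH2CH2 unit back to C3. Ring A is C1–C2–C3–C4–C5–C9 and ring B is C1–C9–C5–C6–C7–C8.

The enantiomer of the ligand that gives (S)-7 is used in step 4; the first run would show which one this is.

**Step 1**
Reactants: 1 3,3-dimethyloxolan-2-one (α,α-dimethyl-γ-butyrolactone)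
Product: 3 3,3-dimethylpent-4-yn-1-ol, via lactol 2 (not isolated)
Conditions: i-Bu2AlH (1.1 equiv), CH2Cl2, −78 °C; then MeOH, K2CO3 (2 equiv), dimethyl (1-diazo-2-oxopropyl)phosphonate (1.3 equiv), −78 °C to rt
Reagents that add atoms: dimethyl (1-diazo-2-oxopropyl)phosphonate, CC(=O)C(=[N+]=[N-])P(=O)(OC)OC
Why: reduction of the lactone stops at the aluminium lactolate and, after methanolysis, the open hydroxy aldehyde (no α-hydrogen) should undergo Seyferth–Gilbert homologation with the Ohira–Bestmann reagent to the terminal alkyne; no stereocentre is formed.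

**Step 2**
Reactants: 3 3,3-dimethylpent-4-yn-1-ol
Product: 4 5-iodo-3,3-dimethylpent-1-yne
Conditions: I2 (1.2 equiv), PPh3 (1.2 equiv), imidazole (1.5 equiv), CH2Cl2, 0 °C to rt
Reagents that add atoms: iodine, [I][I]
Why: Appel iodination (SN2 displacement of the alkoxyphosphonium ion by iodide at a primary carbon) should give the iodide without touching the alkyne.

**Step 3**
Reactants: 4 5-iodo-3,3-dimethylpent-1-yne; 5 methyl 3-oxobutanoate (methyl acetoacetate)
Product: 6 methyl 2-acetyl-5,5-dimethylhept-6-ynoate (racemic)
Conditions: 5 (2.0 equiv), K2CO3 (1.5 equiv), DMF, 50 °C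
Reagents that add atoms: none
Why: C-alkylation of the acetoacetate enolate with a primary iodide (SN2) is standard, the excess of 5 should suppress dialkylation, and the new stereocentre is left racemic because it is planarised as an enol in the next step.

**Step 4**
Reactants: 6 methyl 2-acetyl-5,5-dimethylhept-6-ynoate
Product: 7 methyl (1S)-1-acetyl-3,3-dimethyl-2-methylidenecyclopentane-1-carboxylate
Conditions: (DTBM-SEGPHOS)Pd(OTf)2 (10 mol%, of the handedness that delivers (S)-7), Yb(OTf)3 (20 mol%), AcOH (10 equiv), Et2O, rt
Reagents that add atoms: none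
Why: catalytic enantioselective Conia-ene reaction, in which the chiral divalent palladium enolate of the β-keto ester (formed with the help of Yb(OTf)3) should add 5-exo-dig to the alkyne; this closes the cyclopentane, sets the quaternary centre C3 by catalyst control as the only stereocentre that is bought, and leaves the exocyclic alkene C11=C10 for the key step.

**Step 5**
Reactants: 8 4,4-dimethyloxane-2,6-dione (3,3-dimethylglutaric anhydride)
Product: 9 5-tert-butoxy-3,3-dimethyl-5-oxopentanoic acid
Conditions: t-BuOK (1.05 equiv), THF, 0 °C to rt; aq. HCl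
Reagents that add atoms: potassium tert-butoxide, CC(C)(C)[O-].[K+]
Why: ring opening of the cyclic anhydride by tert-butoxide (acyl substitution) gives the half ester and differentiates the two carboxyl groups without forming a stereocentre.

**Step 6**
Reactants: 9 5-tert-butoxy-3,3-dimethyl-5-oxopentanoic acid
Product: 12 1-tert-butyl 5-methyl 3,3-dimethyl-2-methylidenepentanedioate, via Mannich base 10 (not isolated), via trimethylammonium iodide 11 (not isolated)
Conditions: LiN(i-Pr)2 (2.2 equiv), THF, −78 to −20 °C; CH2=NMe2+ I− (1.2 equiv), −78 °C to rt; MeI (5 equiv), DMF, rt; DBU (2 equiv)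
Reagents that add atoms: N,N-dimethylmethaniminium iodide (Eschenmoser's salt), C=[N+](C)C.[I-]; iodomethane, CI
Why: the dianion forms at the more acidic ester α-carbon, and its Mannich reaction with Eschenmoser's salt, exhaustive methylation (amine quaternised, carboxylate esterified) and E1cB loss of trimethylamine should give the α-methylene ester with the acid-labile tert-butyl ester on the future C7.

**Step 7**
Reactants: 7 methyl (1S)-1-acetyl-3,3-dimethyl-2-methylidenecyclopentane-1-carboxylate; 12 1-tert-butyl 5-methyl 3,3-dimethyl-2-methylidenepentanedioate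
Product: 14 tert-butyl 5-{[(1S)-1-(methoxycarbonyl)-3,3-dimethyl-2-methylidenecyclopentyl]carbonyl}-2,2-dimethyl-4-oxocyclohexane-1-carboxylate (mixture at the two ring stereocentres C5 and C7), via Michael adduct 13 (not isolated)
Conditions: LiN(SiMe3)2 (1.2 equiv), THF, −78 °C; 12 (1.1 equiv), −78 °C to rt; AcOH quench
Reagents that add atoms: none
Why: Michael–Dieckmann annulation, in which the only enolate that 7 can form (C5) adds to the acrylate 12 to make C5–C6, proton transfer returns the ketone enolate, and this closes ring B on the methyl ester to make C5–C9 (the tert-butyl ester is inert, and closure of the C7 enolate on the hindered C3 ester would give a non-enolisable product that reverts) while the methoxide set free is consumed by the acidic 1,3-diketone; C5 and C7 arise as mixtures that do not matter, since C5 is enolisable and C7 becomes a radical.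

**Step 8**
Reactants: 14 tert-butyl ester of the ring B 1,3-diketone
Product: 15 5-{[(1S)-1-(methoxycarbonyl)-3,3-dimethyl-2-methylidenecyclopentyl]carbonyl}-2,2-dimethyl-4-oxocyclohexane-1-carboxylic acid (mixture at C5 and C7)
Conditions: CF3CO2H/CH2Cl2 (1:4), 0 °C
Reagents that add atoms: none
Why: acidolysis of the tert-butyl ester (E1 loss of isobutene) should leave the neopentyl methyl ester untouched, and the exocyclic alkene should resist protonation because the cation would lie next to the carbon that bears two acyl groups and the alkene cannot migrate into the ring between two quaternary carbons.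

**Step 9**
Reactants: 15 ring B carboxylic acid
Product: 17 tricyclic diketo ester (ring B bridged from C5 to C7 by C4–C3–C11–C10; cyclopentane trans-fused at C3–C11; methyl ester on C3; C3 C5 C7 C11 configured as in the target), via N-acyloxyphthalimide 16 (not isolated)
Conditions: N-hydroxyphthalimide (1.1 equiv), i-PrN=C=N-i-Pr (1.1 equiv), DMAP (5 mol%), CH2Cl2, rt; then [Ru(bpy)3](PF6)2 (1 mol%), diethyl 2,6-dimethyl-1,4-dihydropyridine-3,5-dicarboxylate (Hantzsch ester, 1.5 equiv), i-Pr2NEt (2 equiv), CH2Cl2 (5 mM), blue LEDs, rt
Reagents that add atoms: none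
Why: single-electron reduction of 16 by the photoreduced form of [Ru(bpy)3](PF6)2 releases CO2 and the secondary C7 radical, which adds to the unsubstituted terminus C10 of the exocyclic alkene, and the tertiary C11 radical then takes a hydrogen atom from the Hantzsch ester; the closest known reaction type is the reductive decarboxylative radical cyclisation of N-acyloxyphthalimides onto alkenes. The seven-membered ring C3–C4–C5–C6–C7–C10–C11 closes in the 7-endo-trig mode, because the internal alkene carbon C11 is fully substituted and flanked by the quaternary carbons C3 and C12, so that the 6-exo mode is blocked and only attack at CH2 gives a tertiary radical. C7 is set by the tether: C5 is kept planar as the ammonium enolate of the 1,3-diketone, and of the two faces of ring B that the chain C4–C3–C11 could bridge only one leaves the fused cyclopentane on the convex side, so that the (S) centre C3 dictates C7, leaves the ester carbon C2 pointing at C1, and fixes C5 as the only bridgehead epimer that the bicycle allows once it is protonated. C11 is set by hydrogen-atom delivery to the face of the planar radical that is remote from the ester and from the axial methyl group on C8, which gives the trans-fused cyclopentane–cycloheptane of the target. The step needs ring closure to outrun reduction of the C7 radical, which high dilution, the absence of a fast hydrogen donor such as a thiol, and the short tether (two rotatable bonds between ring B and the alkene) should secure.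

**Step 10**
Reactants: 17 tricyclic diketo ester; 18 geranyl acetate, (2E)
Product: 19 C5-geranyl tricyclic diketo ester (as 17 with (2E)-3,7-dimethylocta-2,6-dienyl on the bridgehead C5; C3 C5 C7 C11 as in the target)
Conditions: NaH (1.05 equiv), THF, 0 °C; 18 (1.2 equiv), Pd(PPh3)4 (5 mol%), rt to 40 °C
Reagents that add atoms: none
Why: Tsuji–Trost allylation, in which the sodium enolate of the 1,3-diketone should attack the (π-geranyl)Pd(PPh3)2 cation on carbon at the unsubstituted terminus with retention of the (E) geometry (any O-geranyl ether is returned through the same complex); since C5 is a bridgehead, the geranyl group can enter only from the outer face, so that C5 follows from C7.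

**Step 11**
Reactants: 19 C5-geranyl tricyclic diketo ester
Product: 20 cage trione without the acyl group (5-geranyl-8,8,12,12-tetramethyl cage 2,4,9-trione with hydrogen on C1; all five stereocentres as in the target)
Conditions: LiN(SiMe3)2 (1.5 equiv), THF, −78 to 0 °C; AcOH quench at −78 °C
Reagents that add atoms: none
Why: intramolecular Claisen (Dieckmann-type) condensation, in which C1 is the only enolisable carbon left and its lithium enolate should attack the methyl ester that C3 holds directly above it; this closes ring A and thereby the cage and fixes C1 as a bridgehead, while the low temperature and the lithium counter-ion should keep methoxide from reopening the non-enolisable 1,3-diketone.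

**Step 12**
Reactants: 20 cage trione without the acyl group; 21 isobutyryl chloride
Product: 22 (1S,3S,5R,7R,11R)-5-geranyl-8,8,12,12-tetramethyl-1-(2-methylpropanoyl) cage trione (CNP0313870.1)
Conditions: 2,2,6,6-tetramethylpiperidine (1.6 equiv), n-BuLi (1.5 equiv), THF, −78 to 0 °C (lithium 2,2,6,6-tetramethylpiperidide); 20, −78 °C; 21 (2.0 equiv), −78 to −40 °C; aq. NH4Cl
Reagents that add atoms: none
Why: bridgehead deprotonation by the hydride-free lithium amide (the carbanion is stabilised inductively by the C2 and C9 carbonyl groups and no other acidic hydrogen is left) followed by C-acylation should install the acyl group with retention, because a bridgehead carbanion cannot invert.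

**Compound list**
1 | 3,3-dimethyloxolan-2-one | CC1(C)CCOC1=O | starting material
2 | 3,3-dimethyloxolan-2-ol (lactol) | CC1(C)CCOC1O | intermediate
3 | 3,3-dimethylpent-4-yn-1-ol | C#CC(C)(C)CCO | intermediate
4 | 5-iodo-3,3-dimethylpent-1-yne | C#CC(C)(C)CCI | intermediate
5 | methyl 3-oxobutanoate | CC(=O)CC(=O)OC | starting material
6 | methyl 2-acetyl-5,5-dimethylhept-6-ynoate (racemic) | CC(=O)C(CCC(C)(C)C#C)C(=O)OC | intermediate
7 | methyl (1S)-1-acetyl-3,3-dimethyl-2-methylidenecyclopentane-1-carboxylate | CC(=O)[C@]1(C(=O)OC)CCC(C)(C)C1=C | intermediate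
8 | 4,4-dimethyloxane-2,6-dione | CC1(C)CC(=O)OC(=O)C1 | starting material
9 | 5-tert-butoxy-3,3-dimethyl-5-oxopentanoic acid | CC(C)(C)OC(=O)CC(C)(C)CC(=O)O | intermediate
10 | 5-tert-butoxy-4-[(dimethylamino)methyl]-3,3-dimethyl-5-oxopentanoic acid (Mannich base) | CC(C)(C)OC(=O)C(CN(C)C)C(C)(C)CC(=O)O | intermediate
11 | [2-(tert-butoxycarbonyl)-5-methoxy-3,3-dimethyl-5-oxopentyl]trimethylammonium iodide | CC(C)(C)OC(=O)C(C[N+](C)(C)C)C(C)(C)CC(=O)OC.[I-] | intermediate
12 | 1-tert-butyl 5-methyl 3,3-dimethyl-2-methylidenepentanedioate | CC(C)(C)OC(=O)C(=C)C(C)(C)CC(=O)OC | intermediate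
13 | 1-tert-butyl 5-methyl 2-{3-[(1S)-1-(methoxycarbonyl)-3,3-dimethyl-2-methylidenecyclopentyl]-3-oxopropyl}-3,3-dimethylpentanedioate (Michael adduct) | CC(C)(C)OC(=O)C(CCC(=O)[C@]1(C(=O)OC)CCC(C)(C)C1=C)C(C)(C)CC(=O)OC | intermediate
14 | tert-butyl 5-{[(1S)-1-(methoxycarbonyl)-3,3-dimethyl-2-methylidenecyclopentyl]carbonyl}-2,2-dimethyl-4-oxocyclohexane-1-carboxylate (mixture at C5 and C7) | CC(C)(C)OC(=O)C1CC(C(=O)[C@]2(C(=O)OC)CCC(C)(C)C2=C)C(=O)CC1(C)C | intermediate
15 | 5-{[(1S)-1-(methoxycarbonyl)-3,3-dimethyl-2-methylidenecyclopentyl]carbonyl}-2,2-dimethyl-4-oxocyclohexane-1-carboxylic acid (mixture at C5 and C7) | OC(=O)C1CC(C(=O)[C@]2(C(=O)OC)CCC(C)(C)C2=C)C(=O)CC1(C)C | intermediate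
16 | 1,3-dioxoisoindolin-2-yl ester of 15 | O=C(ON1C(=O)c2ccccc2C1=O)C1CC(C(=O)[C@]2(C(=O)OC)CCC(C)(C)C2=C)C(=O)CC1(C)C | intermediate
17 | tricyclic diketo ester (ring B bridged C5 to C7 by C4–C3–C11–C10, cyclopentane trans-fused at C3–C11, CO2Me on C3) | COC(=O)[C@@]12CCC(C)(C)[C@H]1C[C@@H]1C[C@@H](C(=O)CC1(C)C)C2=O | intermediate
18 | geranyl acetate, (2E) | CC(=O)OC/C=C(\C)CCC=C(C)C | starting material
19 | C5-geranyl tricyclic diketo ester | COC(=O)[C@@]12CCC(C)(C)[C@H]1C[C@@H]1C[C@@](C/C=C(\C)CCC=C(C)C)(C(=O)CC1(C)C)C2=O | intermediate
20 | cage trione with hydrogen on C1 | CC(C)=CCC/C(C)=C/C[C@@]12C[C@H]3C[C@@H]4C(C)(C)CC[C@]4(C1=O)C(=O)[C@@H](C2=O)C3(C)C | intermediate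
21 | isobutyryl chloride | CC(C)C(=O)Cl | starting material
22 | CNP0313870.1 | CC(C)=CCC/C(C)=C/C[C@@]12C[C@H]3C[C@@H]4C(C)(C)CC[C@]4(C1=O)C(=O)[C@@](C(=O)C(C)C)(C2=O)C3(C)C | target

Total step count: 12. Longest linear sequence: 10 (steps 1–4 and 7–12; steps 5 and 6 make the second fragment).

Steps most likely to fail:

1. **Step 9 (key step).** The C7 radical may be reduced by hydrogen-atom transfer before it closes the ring. The fallback replaces the photochemical reduction and its stoichiometric hydrogen donor by a tin chain from an isolated halide, in which the hydride is fed by syringe pump; it sets out from 16 and comes back at 17. Iododecarboxylation of 16 (LiI, PPh3, blue LEDs), in which capture of the radical by iodine should be faster than ring closure, would give the secondary iodide methyl (1S)-1-[(5-iodo-4,4-dimethyl-2-oxocyclohexyl)carbonyl]-3,3-dimethyl-2-methylidenecyclopentane-1-carboxylate F1. Slow addition of Bu3SnH and AIBN to F1 in refluxing benzene at high dilution would keep the stationary hydride concentration low enough for the 7-endo closure and would give 17.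

2. **Step 11.** The hindered C1 enolate may add too slowly to the neopentyl ester, and the methoxide set free may reopen the non-enolisable 1,3-diketone by retro-Claisen cleavage. The fallback closes ring A by an aldol addition to an aldehyde followed by oxidation, so that no alkoxide is set free; it sets out from 19 and comes back at 20. LiAlH4 (THF, reflux) would reduce the ester and the two ketones to the triol F2 (a ketone that resists reduction does no harm, since all carbinols are oxidised again). Dess–Martin periodinane would oxidise F2 to the diketo aldehyde F3. Bu2BOTf/i-Pr2NEt (CH2Cl2, −78 to 0 °C) would turn the C9 ketone into its boron enolate at C1, the only enolisable position, which would add to the aldehyde carbon C2 and give the β-hydroxy diketone F4. A second Dess–Martin oxidation would give 20.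

3. **Step 12.** Proton transfer from the acid chloride or from the acylated product to the bridgehead carbanion may outrun C-acylation. The fallback uses halogen–metal exchange, aldehyde addition and oxidation, sets out from 20 and comes back at 22. The lithiated bridgehead would be quenched with I2 to the bridgehead iodide F5. i-PrMgCl·LiCl would give the less basic bridgehead magnesium reagent, which would add to isobutyraldehyde to give the carbinol F6. Dess–Martin periodinane would oxidise F6 to 22.

**Further compounds**
F1 | step 9 | methyl (1S)-1-[(5-iodo-4,4-dimethyl-2-oxocyclohexyl)carbonyl]-3,3-dimethyl-2-methylidenecyclopentane-1-carboxylate | IC1CC(C(=O)[C@]2(C(=O)OC)CCC(C)(C)C2=C)C(=O)CC1(C)C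
F2 | step 11 | triol from 19 (CH2OH on C3, carbinols at C4 and C9, carbinol configurations unspecified) | OC[C@@]12CCC(C)(C)[C@H]1C[C@@H]1C[C@@](C/C=C(\C)CCC=C(C)C)(C(O)CC1(C)C)C2O
F3 | step 11 | diketo aldehyde (as 19 with CHO in place of CO2Me on C3) | O=C[C@@]12CCC(C)(C)[C@H]1C[C@@H]1C[C@@](C/C=C(\C)CCC=C(C)C)(C(=O)CC1(C)C)C2=O
F4 | step 11 | C2-hydroxy analogue of 20 (β-hydroxy diketone, C2 unspecified) | CC(C)=CCC/C(C)=C/C[C@@]12C[C@H]3C[C@@H]4C(C)(C)CC[C@]4(C1=O)C(O)[C@@H](C2=O)C3(C)C
F5 | step 12 | C1-iodo analogue of 20 | CC(C)=CCC/C(C)=C/C[C@@]12C[C@H]3C[C@@H]4C(C)(C)CC[C@]4(C1=O)C(=O)[C@@](I)(C2=O)C3(C)C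
F6 | step 12 | C1-(1-hydroxy-2-methylpropyl) analogue of 20 (carbinol carbon unspecified) | CC(C)=CCC/C(C)=C/C[C@@]12C[C@H]3C[C@@H]4C(C)(C)CC[C@]4(C1=O)C(=O)[C@@](C(O)C(C)C)(C2=O)C3(C)C
A1 | direct plan | 1-[3-((2E)-3,7-dimethylocta-2,6-dienyl)-2,4,6-trihydroxy-5-(3-methylbut-2-enyl)phenyl]-2-methylpropan-1-one | CC(C)C(=O)c1c(O)c(CC=C(C)C)c(O)c(C/C=C(\C)CCC=C(C)C)c1O
A2 | direct plan | 5-geranyl-4-hydroxy-8,8-dimethyl-1-(2-methylpropanoyl)-3,7-bis(3-methylbut-2-enyl)bicyclo[3.3.1]non-3-ene-2,9-dione (C7 prenyl syn to C3) | CC(C)=CCC/C(C)=C/C[C@]12C[C@@H](CC=C(C)C)C(C)(C)[C@](C(=O)C(C)C)(C1=O)C(=O)C(CC=C(C)C)=C2O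
A3 | direct plan | cage trione carrying prop-1-en-2-yl on C13 (C13 epimers) | CC(C)=CCC/C(C)=C/C[C@@]12C[C@H]3C[C@@H]4C(C)(C)C(C(C)=C)C[C@]4(C1=O)C(=O)[C@@](C(=O)C(C)C)(C2=O)C3(C)C
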